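| setting | epsilon | beta | dawn | dusk |
|---|---|---|---|---|
| D | 0.14 M | 0.22 M | 0.10 M | 0.10 M |
| remark | run made earlier | run made earlier |  |  |
| time |  |  | 2.5 h | 3.0 h |

| run | time / min | G / % | J / % | E / % | D / % |
|---|---|---|---|---|---|
| epsilon | 6.00 | 6.9 | 0.3 | 0.1 | 74.8 |
| epsilon | 20.0 | 15.9 | 2.4 | 1.3 | 44.6 |
| epsilon | 30.0 | 18.0 | 4.7 | 1.3 | 33.4 |
| epsilon | 50.0 | 17.6 | 10.9 | 2.3 | 20.6 |
| epsilon | 60.0 | 17.1 | 13.2 | 3.0 | 16.7 |
| epsilon | 90.0 | 14.4 | 20.5 | 4.3 | 10.6 |
| beta | 6.00 | 6.9 | 0.5 | 0 | 67.9 |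
| beta | 20.0 | 14.1 | 2.5 | 0.7 | 35.8 |
| beta | 30.0 | 14.8 | 4.6 | 0.9 | 26.2 |
| beta | 50.0 | 15.1 | 9.5 | 2.3 | 16.0 |
| beta | 60.0 | 13.8 | 11.3 | 2.8 | 12.9 |
| beta | 90.0 | 11.3 | 17.0 | 3.9 | 7.6 |

(standard deviation of a reading: 0.3 percentage points)



- which of these there is most of at the end, counted by the D in it, dawn (D / G / J / E)
- which of these there is most of at the end, counted by the D in it, dusk (D / G / J / E)
- how much there is at the end of the one of these that leads, in percent of the D charged: dawn
- how much there is at the end of the one of these that leads, in percent of the D charged: dusk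

**Bench note.** To whoever takes over: dawn and dusk each hold D at 0.10 M. Leave that charge alone, because epsilon leaves 50.2% of its D unseen at its last reading, and beta, at the larger charge, leaves more than that, 60.2%.

**J's pace.** Write the balance of D, and J is the entry that keeps climbing while G sags. Between 50.0 min and 90.0 min, epsilon gives 0.900 h⁻¹: this is J's pace, the gain of J divided by the mean G and the time elapsed, a first-order rate constant. Beta gives 0.852 h⁻¹, close to it, despite its different charge.

**What you'll find.** My own reckoning holds G at epsilon's last reading up to the end of dawn, which puts J at 33.5%. For dusk's extra stretch I take G at 0.5 of that reading, which gives 36.7%.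

**The forecast.** It names J for dawn at 35% (31% to 40%) and J for dusk at 39% (34% to 44%), both above mine , and holds that “G goes on first-order and independently of concentration”.

**The result.** J leads dawn at 33.4%, and J leads dusk at 36.9%, both inside the forecast's ranges.

    D ⇌ G (K = 7.60, k = 0.880 h⁻¹)
    G ⇌ E (K = 1.70, k = 0.220 h⁻¹)
    G → J (k = 0.880 h⁻¹)
    D → Z (k = 3.90 × 10⁻⁴ h⁻¹)
    2 D → X (k = 8.40 L mol⁻¹ h⁻¹)

**Why it held.** In dusk, G is made 1.60 times as fast as it is used at 0.471 h, each step taken net, and at 3.00 h that ratio stands at 0.378. G in dusk stands at 16.1% at 1.50 h and at 6.76% at 3.00 h. In dawn, the pace of 0.900 h⁻¹ carried from 1.25 h gives J 34.1%, against 33.4%. Take the neighbour, dusk read at 50 min, with G at 20.5%: the pace gives J a gain of 11 percentage points up to 1.50 h, and the computed gain is 11 points.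

(Readings and results are calculated for an exercise, and the scatter is random.)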